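The ten-membered carbocycle is opened at C5–C6 (germacrane numbering). The contiguous array C4(=C15H2)–C5(OH)–C6(O-lactone), lying between the C3–O–C10 furanone ring and the C6/C7 lactone ring, is the retron of a γ-oxygenated allylmetal adding to an aldehyde. In one operation a γ-acyloxyallylchromium generated with divalent chromium (metal on C15, acyloxy on C5) attacks the C6 aldehyde through C5, closing the carbocycle, unveiling the exo-methylene and setting C5 and C6 anti. The precursor is a furanone carrying a 3-bromo-1-(methoxyacetoxy)propen-2-yl group at C3 and, on C10, a chain with the C8 isobutyrate, the C7 methyl acrylate and the C6 aldehyde.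

Key step: step 17

Remarks on the chemistry:
- Germacrane numbering is used throughout: ring C1–C10, C1 ketone, C3–O–C10 furanone bridge, C15 methylene on C4, lactone carbonyl C12 on O6, C13 methylene on C11, C14 methyl on C10.
- The allyl donor of step 10 carries C6 as a silyloxymethyl group. A plain 2-(bromomethyl)acrylate would leave C7 as CH2 with no way to attach the C6 aldehyde.
- The enol ester is a methoxyacetate, not an acetate. An O5 acetate cannot be cleaved with useful selectivity beside the O8 isobutyrate, whereas a methoxyacetate can (step 19).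
- Compounds 25–28 form as E/Z mixtures at the enol ester (E drawn); both geometries converge in step 17.
- Assumption: 1 and 15 are treated as purchasable.
- In step 10 the (S,S)-ligand is written; which antipode delivers Si-face attack on this aldehyde is to be fixed on a model, and both antipodes are available from valinol.

Step 1
Reactants: 1 2-bromo-3,3-diethoxyprop-1-ene; 2 ethynyltrimethylsilane
Product: 3 (4,4-diethoxy-3-methylidenebut-1-yn-1-yl)trimethylsilane
Conditions: Pd(PPh3)2Cl2 (2 mol %), CuI (4 mol %), Et3N, THF, 40 °C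
Reagents that add atoms: none
Why: Sonogashira coupling of a 1,1-disubstituted vinyl bromide with a terminal alkyne should join C3 to C4 while the acetal keeps C5 masked at the aldehyde level.

Step 2
Reactants: 3 silylated enyne acetal
Product: 4 4,4-diethoxy-3-methylidenebut-1-yne
Conditions: K2CO3 (0.2 equiv), MeOH, 0 °C → rt; carried on as a THF solution
Reagents that add atoms: none
Why: base-catalysed methanolysis of the alkynyl C–Si bond (protodesilylation) should free the terminal alkyne without touching the acetal or the alkene.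

Step 3
Reactants: 5 (S)-citramalic acid
Product: 6 2-[(4S)-2,2,4-trimethyl-5-oxo-1,3-dioxolan-4-yl]acetic acid
Conditions: 2,2-dimethoxypropane, TsOH·H2O (cat.), rt
Reagents that add atoms: 2,2-dimethoxypropane, COC(C)(C)OC
Why: acid-catalysed acetonide (dioxolanone) formation should tie the tertiary hydroxyl to the adjacent carboxyl in a five-membered ring, leaving only the CH2CO2H group free, with the C10 stereocenter untouched.

Step 4
Reactants: 6 dioxolanone acid
Product: 8 (3S)-3-hydroxy-3-methyloxolan-2-one, via hydroxy dioxolanone 7 (not isolated)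
Conditions: BH3·SMe2, THF, 0 °C → rt; MeOH; then TsOH·H2O (cat.), CH2Cl2, rt
Reagents that add atoms: none
Why: chemoselective borane reduction of the free carboxylic acid (faster than the dioxolanone carbonyl) followed by acid-catalysed translactonisation with loss of acetone should give the hydroxy lactone, in which C8 is a masked primary alcohol and C1 an acyl donor.

Step 5
Reactants: 4 enyne acetal; 8 hydroxy lactone
Product: 10 (6S)-1,1-diethoxy-6,8-dihydroxy-6-methyl-2-methylideneoct-3-yn-5-one, via lithium acetylide 9 (not isolated)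
Conditions: 4 (2.5 equiv), n-BuLi (2.4 equiv), THF, −78 °C; then 8, −78 → −40 °C; AcOH, −78 °C
Reagents that add atoms: none
Why: addition of an alkynyllithium to a γ-lactone should stop at the ketone level because the lithium lactolate survives at low temperature, the first equivalent of acetylide only deprotonating the tertiary hydroxyl.

Step 6
Reactants: 10 hydroxy ynone
Product: 12 (2S)-5-(3,3-diethoxyprop-1-en-2-yl)-2-(2-hydroxyethyl)-2-methylfuran-3(2H)-one, via enaminone 11 (not isolated)
Conditions: Et2NH (1.5 equiv), EtOH, rt; then AcOH (1 equiv), rt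
Reagents that add atoms: none
Why: hydroxy-ynone cyclisation to a 3(2H)-furanone, in which conjugate addition of the amine gives the β-amino enone and the tertiary C10 hydroxyl then displaces the amine by 5-exo-trig addition–elimination, the primary hydroxyl being unable to compete because it would need a seven-membered ring.

Step 7
Reactants: 12 furanone alcohol
Product: 13 2-[(2S)-5-(3,3-diethoxyprop-1-en-2-yl)-2-methyl-3-oxo-2,3-dihydrofuran-2-yl]acetaldehyde
Conditions: Dess–Martin periodinane, NaHCO3, CH2Cl2, 0 °C → rt; used crude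
Reagents that add atoms: none
Why: Dess–Martin oxidation under buffered, non-basic conditions should give the C8 aldehyde without β-elimination of the furanone oxygen from C10.

Step 8
Reactants: 14 methyl acrylate; 15 2-[(tert-butyldiphenylsilyl)oxy]acetaldehyde
Product: 16 methyl 4-[(tert-butyldiphenylsilyl)oxy]-3-hydroxy-2-methylidenebutanoate (racemic)
Conditions: DABCO (0.3 equiv), excess 14, neat, rt
Reagents that add atoms: none
Why: Morita–Baylis–Hillman reaction of an unhindered α-oxygenated aldehyde should join C11 to C7, the carbinol stereocenter being of no consequence because it becomes sp2 in step 9.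

Step 9
Reactants: 16 Morita–Baylis–Hillman alcohol
Product: 17 methyl (2Z)-2-(bromomethyl)-4-[(tert-butyldiphenylsilyl)oxy]but-2-enoate
Conditions: NBS, Me2S, CH2Cl2, −20 °C → rt
Reagents that add atoms: N-bromosuccinimide, O=C1CCC(=O)N1Br
Why: bromination through the alkoxysulfonium salt with allylic transposition (SN2') should give the trisubstituted acrylate in its more stable Z form, with the silyloxymethyl group cis to CH2Br.

Step 10
Reactants: 13 furanone aldehyde; 17 allylic bromide
Product: 19 homoallylic alcohol (7S,8R,10S), via trimethylsilyl ether 18 (not isolated)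
Conditions: CrCl2 (10 mol %), (S,S)-1,8-bis(4-isopropyl-4,5-dihydrooxazol-2-yl)-3,6-diphenyl-9H-carbazole (12 mol %), Mn powder (2 equiv), TMSCl (2 equiv), i-Pr2NEt (0.3 equiv), THF, rt; then 0.5 M aq. citric acid, THF, 0 °C
Reagents that add atoms: none
Why: catalytic asymmetric Nozaki–Hiyama–Kishi 2-(alkoxycarbonyl)allylation, in which the allylchromium keeps the silyloxymethyl group cis to CH2–Cr and adds through C7 in a chair (Zimmerman–Traxler) transition state to give the syn C7/C8 pair, while the tridentate bis(oxazolinyl)carbazole ligand directs attack to the Si face of the C8 aldehyde (8R), the remote C10 centre exerting little bias and the ketone, esters and acetal being inert to organochromium.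

Step 11
Reactants: 19 homoallylic alcohol; 20 isobutyric anhydride
Product: 21 C8 isobutyrate (7S,8R,10S)
Conditions: DMAP (0.1 equiv), Et3N, CH2Cl2, 0 °C
Reagents that add atoms: none
Why: DMAP-catalysed acyl transfer to the secondary alcohol, run cold and directly on fresh 19, should outpace lactonisation of O8 onto the acrylate ester and leaves all stereocenters untouched.

Step 12
Reactants: 21 acetal isobutyrate
Product: 22 C5 enal (7S,8R,10S)
Conditions: 1 M aq. HCl, THF, 0 °C → rt; used at once
Reagents that add atoms: water, O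
Why: acid-catalysed acetal hydrolysis should unveil the 2-substituted acrolein while the tert-butyldiphenylsilyl ether and the three esters tolerate dilute acid.

Step 13
Reactants: 23 methoxyacetyl chloride
Product: 24 methoxyacetyl bromide
Conditions: TMSBr (1.5 equiv), neat, rt → 50 °C; distilled
Reagents that add atoms: bromotrimethylsilane, C[Si](C)(C)Br
Why: halogen exchange between an acyl chloride and bromotrimethylsilane is driven by removal of the volatile chlorosilane.

Step 14
Reactants: 22 C5 enal; 24 methoxyacetyl bromide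
Product: 25 bromopropenyl methoxyacetate with C6 silyl ether (7S,8R,10S)
Conditions: ZnCl2 (1 mol %), CH2Cl2, −30 → 0 °C
Reagents that add atoms: none
Why: Lewis-acid-catalysed conjugate (1,4-) addition of an acyl bromide to an enal should acylate the aldehyde oxygen and deliver bromide to C15, giving the conjugated 3-bromoprop-1-enyl ester as the thermodynamic product, the bulky silyl ether resisting acylative cleavage and the furanone carbonyl forming no stable adduct.

Step 15
Reactants: 25 silyl ether
Product: 26 C6 primary alcohol (7S,8R,10S)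
Conditions: HF·pyridine, THF, 0 °C → rt, polypropylene vessel
Reagents that add atoms: none
Why: fluoride-mediated Si–O cleavage under acidic, non-nucleophilic conditions should spare the allylic bromide, the enol ester and the other esters.

Step 16
Reactants: 26 C6 primary alcohol
Product: 27 furanone bromopropenyl methoxyacetate aldehyde (7R,8R,10S)
Conditions: Dess–Martin periodinane, NaHCO3, CH2Cl2, 0 °C; used at once
Reagents that add atoms: none
Why: Dess–Martin oxidation is fast and near neutral, so the C7 centre, which is α to the new aldehyde and allylic to the acrylate, should neither epimerise nor slide into conjugation.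

Step 17
Reactants: 27 furanone bromopropenyl methoxyacetate aldehyde
Product: 29 macrocyclic C5 methoxyacetate C6 alcohol (5S,6R,7S,8R,10S), via allylchromium 28 (not isolated)
Conditions: CrCl2 (10 equiv), THF, 25 °C, 27 added by syringe pump over 10 h (final 1 mM); pH 7 phosphate buffer, 0 °C
Reagents that add atoms: none
Why: Proposed new method: two equivalents of divalent chromium reduce the allylic C15–Br bond of 27 to the trivalent allylchromium 28, whose 1,3-metal shift lets both enol ester isomers settle in the geometry with the acyloxy group trans to CH2–Cr, and 28 then adds through C5 to the C6 aldehyde in a six-membered chair (Zimmerman–Traxler) transition state. The closest known reactions are the intermolecular chromium- or indium-mediated additions of 3-bromopropenyl esters to aldehydes, which give anti alk-1-ene-3,4-diol monoesters, and chromium-mediated closures of ten-membered rings from simple allylic bromides; their combination on a 2-substituted reagent is the untested part. The carbocycle closes in a 10-exo-trig mode at the aldehyde carbon, the carbonyl oxygen staying outside the ring and C4=C15 emerging as the exocyclic methylene. C5 is set by the chair, in which the pseudo-equatorial acyloxy group gives the anti (5S,6R) pair, and C6 is set by C7 through Felkin–Anh attack on the Si face of the aldehyde with the acrylate unit perpendicular to the carbonyl. The step needs selectivity for the aldehyde over the C1 ketone and three ester groups (inherent to organochromium reagents), γ- over α-attack (enforced by the cyclic transition state) and cyclisation over oligomerisation (slow addition to 1 mM, with the flat furanone and the C7/C8 substituents shortening the reactive chain).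

Step 18
Reactants: 29 macrocyclic hydroxy ester
Product: 30 lactone C5 methoxyacetate (5S,6R,7R,8R,10S)
Conditions: TsOH·H2O (0.1 equiv), CH2Cl2, rt
Reagents that add atoms: none
Why: acid-catalysed lactonisation (intramolecular transesterification) of O6 onto C12 should close the five-membered α-methylene lactone, acid being chosen because it does not promote migration of the methoxyacetyl group and any lactone already formed in step 17 converges here.

Step 19
Reactants: 30 lactone C5 methoxyacetate
Product: 31 CNP0384113.2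
Conditions: Yb(OTf)3 (0.3 equiv), MeOH, 0 °C → rt
Reagents that add atoms: none
Why: Lewis-acid-catalysed chemoselective methanolysis of a methoxyacetate, in which bidentate binding of ytterbium triflate to the α-methoxy ester activates only that acyl group, should free O5 while the isobutyrate and the lactone stay intact and no alkoxide is present to add to the α-methylene lactone.

Compound list
1 | 2-bromo-3,3-diethoxyprop-1-ene | C=C(Br)C(OCC)OCC | starting material
2 | ethynyltrimethylsilane | C#C[Si](C)(C)C | starting material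
3 | (4,4-diethoxy-3-methylidenebut-1-yn-1-yl)trimethylsilane | C=C(C#C[Si](C)(C)C)C(OCC)OCC | intermediate
4 | 4,4-diethoxy-3-methylidenebut-1-yne | C=C(C#C)C(OCC)OCC | intermediate
5 | (S)-citramalic acid, (2S)-2-hydroxy-2-methylbutanedioic acid | OC(=O)C[C@](C)(O)C(=O)O | starting material
6 | 2-[(4S)-2,2,4-trimethyl-5-oxo-1,3-dioxolan-4-yl]acetic acid | CC1(C)OC(=O)[C@](C)(CC(=O)O)O1 | intermediate
7 | (5S)-5-(2-hydroxyethyl)-2,2,5-trimethyl-1,3-dioxolan-4-one | CC1(C)OC(=O)[C@](C)(CCO)O1 | intermediate
8 | (3S)-3-hydroxy-3-methyloxolan-2-one | C[C@]1(O)CCOC1=O | intermediate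
9 | (4,4-diethoxy-3-methylidenebut-1-yn-1-yl)lithium | [Li]C#CC(=C)C(OCC)OCC | intermediate
10 | (6S)-1,1-diethoxy-6,8-dihydroxy-6-methyl-2-methylideneoct-3-yn-5-one | OCC[C@](C)(O)C(=O)C#CC(=C)C(OCC)OCC | intermediate
11 | (3E,6S)-3-(diethylamino)-1,1-diethoxy-6,8-dihydroxy-6-methyl-2-methylideneoct-3-en-5-one | CCN(CC)/C(=C/C(=O)[C@@](C)(O)CCO)C(=C)C(OCC)OCC | intermediate
12 | (2S)-5-(3,3-diethoxyprop-1-en-2-yl)-2-(2-hydroxyethyl)-2-methylfuran-3(2H)-one | CCOC(OCC)C(=C)C1=CC(=O)[C@](C)(CCO)O1 | intermediate
13 | 2-[(2S)-5-(3,3-diethoxyprop-1-en-2-yl)-2-methyl-3-oxo-2,3-dihydrofuran-2-yl]acetaldehyde | CCOC(OCC)C(=C)C1=CC(=O)[C@](C)(CC=O)O1 | intermediate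
14 | methyl acrylate | C=CC(=O)OC | starting material
15 | 2-[(tert-butyldiphenylsilyl)oxy]acetaldehyde | O=CCO[Si](c1ccccc1)(c1ccccc1)C(C)(C)C | starting material
16 | methyl 4-[(tert-butyldiphenylsilyl)oxy]-3-hydroxy-2-methylidenebutanoate (racemic) | C=C(C(=O)OC)C(O)CO[Si](c1ccccc1)(c1ccccc1)C(C)(C)C | intermediate
17 | methyl (2Z)-2-(bromomethyl)-4-[(tert-butyldiphenylsilyl)oxy]but-2-enoate | BrC/C(=C\CO[Si](c1ccccc1)(c1ccccc1)C(C)(C)C)C(=O)OC | intermediate
18 | O8-trimethylsilyl ether of 19 | CCOC(OCC)C(=C)C1=CC(=O)[C@](C)(C[C@@H](O[Si](C)(C)C)[C@H](CO[Si](c2ccccc2)(c2ccccc2)C(C)(C)C)C(=C)C(=O)OC)O1 | intermediate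
19 | methyl (3S,4R)-3-{[(tert-butyldiphenylsilyl)oxy]methyl}-5-[(2S)-5-(3,3-diethoxyprop-1-en-2-yl)-2-methyl-3-oxo-2,3-dihydrofuran-2-yl]-4-hydroxy-2-methylidenepentanoate | CCOC(OCC)C(=C)C1=CC(=O)[C@](C)(C[C@@H](O)[C@H](CO[Si](c2ccccc2)(c2ccccc2)C(C)(C)C)C(=C)C(=O)OC)O1 | intermediate
20 | isobutyric anhydride (2-methylpropanoic anhydride) | CC(C)C(=O)OC(=O)C(C)C | starting material
21 | methyl (3S,4R)-3-{[(tert-butyldiphenylsilyl)oxy]methyl}-5-[(2S)-5-(3,3-diethoxyprop-1-en-2-yl)-2-methyl-3-oxo-2,3-dihydrofuran-2-yl]-2-methylidene-4-[(2-methylpropanoyl)oxy]pentanoate | CCOC(OCC)C(=C)C1=CC(=O)[C@](C)(C[C@@H](OC(=O)C(C)C)[C@H](CO[Si](c2ccccc2)(c2ccccc2)C(C)(C)C)C(=C)C(=O)OC)O1 | intermediate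
22 | methyl (3S,4R)-3-{[(tert-butyldiphenylsilyl)oxy]methyl}-5-[(2S)-2-methyl-3-oxo-5-(3-oxoprop-1-en-2-yl)-2,3-dihydrofuran-2-yl]-2-methylidene-4-[(2-methylpropanoyl)oxy]pentanoate | O=CC(=C)C1=CC(=O)[C@](C)(C[C@@H](OC(=O)C(C)C)[C@H](CO[Si](c2ccccc2)(c2ccccc2)C(C)(C)C)C(=C)C(=O)OC)O1 | intermediate
23 | methoxyacetyl chloride | COCC(=O)Cl | starting material
24 | methoxyacetyl bromide | COCC(=O)Br | intermediate
25 | methyl (3S,4R)-5-[(2S)-5-{(1E)-3-bromo-1-[(methoxyacetyl)oxy]prop-1-en-2-yl}-2-methyl-3-oxo-2,3-dihydrofuran-2-yl]-3-{[(tert-butyldiphenylsilyl)oxy]methyl}-2-methylidene-4-[(2-methylpropanoyl)oxy]pentanoate (E/Z mixture, E drawn) | BrC/C(=C/OC(=O)COC)C1=CC(=O)[C@](C)(C[C@@H](OC(=O)C(C)C)[C@H](CO[Si](c2ccccc2)(c2ccccc2)C(C)(C)C)C(=C)C(=O)OC)O1 | intermediate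
26 | methyl (3S,4R)-5-[(2S)-5-{(1E)-3-bromo-1-[(methoxyacetyl)oxy]prop-1-en-2-yl}-2-methyl-3-oxo-2,3-dihydrofuran-2-yl]-3-(hydroxymethyl)-2-methylidene-4-[(2-methylpropanoyl)oxy]pentanoate (E/Z mixture, E drawn) | BrC/C(=C/OC(=O)COC)C1=CC(=O)[C@](C)(C[C@@H](OC(=O)C(C)C)[C@H](CO)C(=C)C(=O)OC)O1 | intermediate
27 | methyl (3R,4R)-5-[(2S)-5-{(1E)-3-bromo-1-[(methoxyacetyl)oxy]prop-1-en-2-yl}-2-methyl-3-oxo-2,3-dihydrofuran-2-yl]-3-formyl-2-methylidene-4-[(2-methylpropanoyl)oxy]pentanoate (E/Z mixture, E drawn; precursor of the key step) | BrC/C(=C/OC(=O)COC)C1=CC(=O)[C@](C)(C[C@@H](OC(=O)C(C)C)[C@H](C=O)C(=C)C(=O)OC)O1 | intermediate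
28 | allylchromium dichloride derived from 27 (trivalent chromium on C15 in place of bromine, acyloxy trans to CH2–Cr) | Cl[Cr](Cl)C/C(=C/OC(=O)COC)C1=CC(=O)[C@](C)(C[C@@H](OC(=O)C(C)C)[C@H](C=O)C(=C)C(=O)OC)O1 | intermediate
29 | methyl 2-[(5S,6R,7S,8R,10S)-6-hydroxy-5-[(methoxyacetyl)oxy]-10-methyl-4-methylidene-8-[(2-methylpropanoyl)oxy]-1-oxo-3,10-epoxycyclodec-2-en-7-yl]prop-2-enoate (germacrane locants; product of the key step) | C=C(C(=O)OC)[C@@H]1[C@H](OC(=O)C(C)C)C[C@]2(C)OC(=CC2=O)C(=C)[C@H](OC(=O)COC)[C@@H]1O | intermediate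
30 | (5S,6R,7R,8R,10S)-5-[(methoxyacetyl)oxy]-8-[(2-methylpropanoyl)oxy]-1-oxo-3,10-epoxygermacra-2,4(15),11(13)-trien-12,6-olide | C=C1C(=O)O[C@@H]2[C@H]1[C@H](OC(=O)C(C)C)C[C@]1(C)OC(=CC1=O)C(=C)[C@@H]2OC(=O)COC | intermediate
31 | CNP0384113.2, (5S,6R,7R,8R,10S)-5-hydroxy-8-[(2-methylpropanoyl)oxy]-1-oxo-3,10-epoxygermacra-2,4(15),11(13)-trien-12,6-olide | C=C1C(=O)O[C@@H]2[C@H]1[C@H](OC(=O)C(C)C)C[C@]1(C)OC(=CC1=O)C(=C)[C@@H]2O | target

Total step count: 19. Longest linear sequence: 14 steps, from 5 to 31 (steps 3–7, 10–12 and 14–19).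

Steps most likely to fail

Step 17 (the step that carries the new-method label). The ring closure may lose to oligomerisation or to simple reduction of the C–Br bond. The methoxyacetyl group may migrate from O5 to the new chromium alkoxide on O6. The 2-substituted allylchromium may react through the other geometry and give the syn pair. The C7 centre may epimerise before the ring closes. The fallback removes the γ-acyloxy group, which is the untested element, and brings in O5 after ring closure by C–H oxidation. It sets out from enal 22 and comes back at 31. Luche reduction of 22 (NaBH4, CeCl3·7H2O, MeOH, −78 °C) would give the allylic alcohol F1. An Appel reaction (CBr4, PPh3) would give the 2-substituted allylic bromide F2. HF·pyridine would free the C6 primary alcohol F3, and Dess–Martin oxidation would give the aldehyde F4. CrCl2 in THF at high dilution, the established chromium closure of ten-membered rings from simple allylic bromides, would give the macrocyclic homoallylic alcohol F5, with C6 again set by Felkin–Anh control from C7. Acid-catalysed lactonisation would give the 5-deoxy lactone F6. Allylic hydroxylation with SeO2 and t-BuOOH at C5, the only sp3 position allylic to C4=C15, would then lead to 31; the face selectivity at C5 would have to be established.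

Step 14. The conjugate addition may be overtaken by dimerisation of the reactive 2-substituted acrolein, by acylative cleavage of the silyl ether, or by unproductive acylation at the furanone carbonyl, so that the bromopropenyl ester is not obtained cleanly. The fallback avoids the enol ester altogether and forms C5–C6 by a reductive pinacol macrocyclisation, a known route to ten-membered carbocyclic diols. It sets out from 21 and comes back at 31. HF·pyridine on 21 would give the C6 alcohol F7, Dess–Martin oxidation the C6 aldehyde F8, and dilute aqueous acid the dialdehyde F9. SmI2 in THF at −78 °C under high dilution would couple the two carbonyl carbons to the C5,C6-diol F10, of which the erythro isomer is needed. Acid would then lactonise O6, the five-membered mode, onto the methyl ester to give 31 directly, with O5 already free.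

Step 10. Facial control by the ligand may be insufficient, which would give the (7R,8S) syn isomer as well. The allylchromium may lose silyloxide in a 1,4-elimination to a diene. The aldehyde may open by β-elimination of the furanone oxygen. The fallback replaces the chromium reagent by an allylboronate, whose carbon–boron bond does not eliminate and which reacts through a closed chair with strict syn transfer of the alkene geometry. It sets out from 17 and comes back at 19. Palladium-catalysed borylation of 17 with bis(pinacolato)diboron (Pd2(dba)3, toluene, 50 °C) would give the allylboronate F11. Its addition to aldehyde 13, catalysed by a chiral BINOL-derived phosphoric acid in toluene at low temperature, would give 19 after aqueous work-up; should the catalyst not control the aldehyde face, the two syn diastereomers would be separated at this stage.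

Further compounds
F1 | step 17 | methyl (3S,4R)-3-{[(tert-butyldiphenylsilyl)oxy]methyl}-5-[(2S)-5-(3-hydroxyprop-1-en-2-yl)-2-methyl-3-oxo-2,3-dihydrofuran-2-yl]-2-methylidene-4-[(2-methylpropanoyl)oxy]pentanoate | OCC(=C)C1=CC(=O)[C@](C)(C[C@@H](OC(=O)C(C)C)[C@H](CO[Si](c2ccccc2)(c2ccccc2)C(C)(C)C)C(=C)C(=O)OC)O1
F2 | step 17 | methyl (3S,4R)-5-[(2S)-5-(3-bromoprop-1-en-2-yl)-2-methyl-3-oxo-2,3-dihydrofuran-2-yl]-3-{[(tert-butyldiphenylsilyl)oxy]methyl}-2-methylidene-4-[(2-methylpropanoyl)oxy]pentanoate | BrCC(=C)C1=CC(=O)[C@](C)(C[C@@H](OC(=O)C(C)C)[C@H](CO[Si](c2ccccc2)(c2ccccc2)C(C)(C)C)C(=C)C(=O)OC)O1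
F3 | step 17 | methyl (3S,4R)-5-[(2S)-5-(3-bromoprop-1-en-2-yl)-2-methyl-3-oxo-2,3-dihydrofuran-2-yl]-3-(hydroxymethyl)-2-methylidene-4-[(2-methylpropanoyl)oxy]pentanoate | BrCC(=C)C1=CC(=O)[C@](C)(C[C@@H](OC(=O)C(C)C)[C@H](CO)C(=C)C(=O)OC)O1
F4 | step 17 | methyl (3R,4R)-5-[(2S)-5-(3-bromoprop-1-en-2-yl)-2-methyl-3-oxo-2,3-dihydrofuran-2-yl]-3-formyl-2-methylidene-4-[(2-methylpropanoyl)oxy]pentanoate | BrCC(=C)C1=CC(=O)[C@](C)(C[C@@H](OC(=O)C(C)C)[C@H](C=O)C(=C)C(=O)OC)O1
F5 | step 17 | methyl 2-[(6S,7S,8R,10S)-6-hydroxy-10-methyl-4-methylidene-8-[(2-methylpropanoyl)oxy]-1-oxo-3,10-epoxycyclodec-2-en-7-yl]prop-2-enoate (germacrane locants) | C=C(C(=O)OC)[C@@H]1[C@H](OC(=O)C(C)C)C[C@]2(C)OC(=CC2=O)C(=C)C[C@@H]1O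
F6 | step 17 | (6S,7S,8R,10S)-8-[(2-methylpropanoyl)oxy]-1-oxo-3,10-epoxygermacra-2,4(15),11(13)-trien-12,6-olide (5-deoxy-31) | C=C1C(=O)O[C@@H]2[C@H]1[C@H](OC(=O)C(C)C)C[C@]1(C)OC(=CC1=O)C(=C)C2
F7 | step 14 | methyl (3S,4R)-5-[(2S)-5-(3,3-diethoxyprop-1-en-2-yl)-2-methyl-3-oxo-2,3-dihydrofuran-2-yl]-3-(hydroxymethyl)-2-methylidene-4-[(2-methylpropanoyl)oxy]pentanoate | CCOC(OCC)C(=C)C1=CC(=O)[C@](C)(C[C@@H](OC(=O)C(C)C)[C@H](CO)C(=C)C(=O)OC)O1
F8 | step 14 | methyl (3R,4R)-5-[(2S)-5-(3,3-diethoxyprop-1-en-2-yl)-2-methyl-3-oxo-2,3-dihydrofuran-2-yl]-3-formyl-2-methylidene-4-[(2-methylpropanoyl)oxy]pentanoate | CCOC(OCC)C(=C)C1=CC(=O)[C@](C)(C[C@@H](OC(=O)C(C)C)[C@H](C=O)C(=C)C(=O)OC)O1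
F9 | step 14 | methyl (3R,4R)-3-formyl-5-[(2S)-2-methyl-3-oxo-5-(3-oxoprop-1-en-2-yl)-2,3-dihydrofuran-2-yl]-2-methylidene-4-[(2-methylpropanoyl)oxy]pentanoate | O=CC(=C)C1=CC(=O)[C@](C)(C[C@@H](OC(=O)C(C)C)[C@H](C=O)C(=C)C(=O)OC)O1
F10 | step 14 | methyl 2-[(5S,6R,7S,8R,10S)-5,6-dihydroxy-10-methyl-4-methylidene-8-[(2-methylpropanoyl)oxy]-1-oxo-3,10-epoxycyclodec-2-en-7-yl]prop-2-enoate (germacrane locants) | C=C(C(=O)OC)[C@@H]1[C@H](OC(=O)C(C)C)C[C@]2(C)OC(=CC2=O)C(=C)[C@H](O)[C@@H]1O
F11 | step 10 | methyl (2E)-4-[(tert-butyldiphenylsilyl)oxy]-2-[(4,4,5,5-tetramethyl-1,3,2-dioxaborolan-2-yl)methyl]but-2-enoate | CC1(C)OB(C/C(=C\CO[Si](c2ccccc2)(c2ccccc2)C(C)(C)C)C(=O)OC)OC1(C)C
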